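## Retrosynthetic overview

- **Feature:** ring A carries OH (C3), OMe (C4) and Br (C5) on three adjacent carbons and the chain at C1. This is the pattern of a mirror-symmetric 5-substituted 2-methoxycyclohexane-1,3-dione in which one C=O ends as C–OH and the other as C–Br.
- **Late stage:** target ⇒ (acidic methanol) (R)-2,3-diarylpropanoic acid ⇒ (asymmetric hydrogenation, sets C2) (E)-2,3-diarylacrylic acid ⇒ (Perkin, C2=C3) ring A arylacetic acid + ring B aldehyde.
- **Ring A:** acid ⇒ 3-bromo-2-methoxycyclohexenone (dehydrogenation) ⇒ symmetric dione ⇒ Michael–Dieckmann annulation of methyl 4-methoxyacetoacetate with dimethyl glutaconate (bonds C1–C2 and C4–C5 of ring A).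
- **Ring B:** bought as an arene. 5-Bromovanillin is brominated at C6 and O-demethylated.
- **Order:** ring A carbocycle (step 1), its aromatisation (step 4), union with ring B (step 8), stereocentre (step 9).

Key step: step 1

Assumption: both antipodes of the SpinPHOX ligand are accessible; the one that delivers H2 to the Si face of C2 of the acrylic acid in step 9 (giving R) is identified in a first small run, with the absolute configuration read from anomalous X-ray scattering of the three bromine atoms.

## Route

Step 1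
Reactants: 1 methyl 4-methoxyacetoacetate; 2 dimethyl (E)-glutaconate
Product: 4 methyl 3-methoxy-6-(2-methoxy-2-oxoethyl)-2,4-dioxocyclohexane-1-carboxylate, via Michael adduct 3 (not isolated)
Conditions: 1 (1.2 equiv), NaOMe (1.2 equiv), MeOH, 0 °C; 2 added over 2 h, rt; then reflux, 16 h; 1 M HCl to pH 2
Reagents that add atoms: none
Why: The sodium enolate of 1, formed at its doubly activated C2 with no methoxide left over, adds in a Michael reaction to C3 of 2 and gives keto triester 3, whose two CH2CO2Me arms are identical (new bond C1–C2 of ring A). On heating, equilibrating methoxide produces the enolate at the MeOCH2 carbon, which attacks one arm ester in a Dieckmann condensation, a 6-(enolendo)-exo-trig closure that forms C4–C5 and completes the carbocycle of ring A. The closest known reaction type is the Michael–Dieckmann synthesis of 4-alkoxycarbonylcyclohexane-1,3-diones from acetoacetates and crotonate-type esters. Site selectivity lies in the substrate: every other carbanion–ester pairing in 3 would give a four-membered ring, O-acylation is reversible under methoxide, and the final deprotonation of 4 to its delocalised enolate draws all equilibria forward. Chemoselectivity against self-condensation of 2 rests on the lower pKa of 1, which keeps 2 largely neutral, and on the slow addition of 2. The sp3 ring centres of 4 are enolisable or are erased in step 4, so no stereocontrol is needed.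

Step 2
Reactants: 4 methyl 3-methoxy-6-(2-methoxy-2-oxoethyl)-2,4-dioxocyclohexane-1-carboxylate
Product: 5 methyl 2-(4-methoxy-3,5-dioxocyclohexyl)acetate
Conditions: NaCl (1.2 equiv), H2O (3 equiv), DMSO, 140 °C
Reagents that add atoms: none
Why: Krapcho dealkoxycarbonylation removes only the ring ester, because it alone is β to a ketone and can leave as CO2 from a stabilised dione enolate, while the isolated side-chain ester survives as the protecting group of the future arylacetic acid (a free acid would be turned into an acyl bromide in step 3).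

Step 3
Reactants: 5 methyl 2-(4-methoxy-3,5-dioxocyclohexyl)acetate
Product: 7 methyl 2-(3-bromo-4-methoxy-5-oxocyclohex-3-en-1-yl)acetate (racemic), via enoloxyphosphonium bromide 6 (not isolated)
Conditions: Ph3PBr2 (1.15 equiv), Et3N (1.2 equiv), CH2Cl2, 0 °C → rt
Reagents that add atoms: dibromotriphenylphosphorane, BrP(Br)(c1ccccc1)(c1ccccc1)c1ccccc1
Why: This is the known conversion of cyclic 1,3-diones into 3-bromoenones, in which the enol oxygen attacks phosphorus to give 6 and bromide substitutes by conjugate addition–elimination with loss of Ph3PO; the two carbonyl groups of 5 are enantiotopic, so only one constitution can form, as a racemate whose stereocentre vanishes in step 4.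

Step 4
Reactants: 7 methyl 2-(3-bromo-4-methoxy-5-oxocyclohex-3-en-1-yl)acetate
Product: 10 methyl 2-(3-bromo-5-hydroxy-4-methoxyphenyl)acetate, via silyl dienol ether 8 (not isolated), via dibromo enone 9 (not isolated)
Conditions: TMSOTf (1.15 equiv), Et3N (1.5 equiv), CH2Cl2, 0 °C; pentane, filter, concentrate; NBS (1.0 equiv), THF, −78 → 0 °C; DBU (2.5 equiv), 0 °C → rt; 1 M HCl
Reagents that add atoms: none
Why: In this halogenation–dehydrohalogenation of a ketone through its silyl enol ether, soft enolisation at the CH2 next to the carbonyl gives 8, NBS brominates its terminal carbon to 9, and DBU removes HBr, after which enolisation to the arene is irreversible; NBS is consumed before any phenol exists, so ring bromination should be avoided.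

Step 5
Reactants: 10 methyl 2-(3-bromo-5-hydroxy-4-methoxyphenyl)acetate
Product: 11 2-(3-bromo-5-hydroxy-4-methoxyphenyl)acetic acid
Conditions: LiOH·H2O (3 equiv), THF/H2O, rt; 1 M HCl
Reagents that add atoms: lithium hydroxide, [Li+].[OH-]
Why: This is a standard saponification of an unhindered methyl ester, in which the phenoxide, the aryl bromide and the aryl methyl ether are inert.

Step 6
Reactants: 12 5-bromovanillin
Product: 13 2,3-dibromo-4-hydroxy-5-methoxybenzaldehyde (5,6-dibromovanillin)
Conditions: Br2 (1.2 equiv), Fe powder (5 mol %), AcOH, 80 °C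
Reagents that add atoms: bromine, BrBr
Why: In this electrophilic aromatic bromination, the position para to OMe (C6 of the vanillin numbering) is the more activated of the two free positions, so the second bromine enters next to the first and gives the 2,3-dibromo pattern of ring B.

Step 7
Reactants: 13 2,3-dibromo-4-hydroxy-5-methoxybenzaldehyde
Product: 14 2,3-dibromo-4,5-dihydroxybenzaldehyde
Conditions: AlCl3 (1.3 equiv), pyridine (4.5 equiv), CH2Cl2, reflux; 2 M HCl
Reagents that add atoms: none
Why: In this Lewis-acid ether cleavage assisted by the neighbouring phenol, aluminium chelates the ortho hydroxy/methoxy pair and pyridine takes the activated methyl group by SN2, which is selective for guaiacol-type ethers and leaves the aldehyde and C–Br bonds alone.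

Step 8
Reactants: 11 2-(3-bromo-5-hydroxy-4-methoxyphenyl)acetic acid; 14 2,3-dibromo-4,5-dihydroxybenzaldehyde
Product: 17 (E)-2-(3-acetoxy-5-bromo-4-methoxyphenyl)-3-(4,5-diacetoxy-2,3-dibromophenyl)acrylic acid, via diacetoxy aldehyde 15 (not isolated), via mixed anhydride 16 (not isolated)
Conditions: Ac2O (10 equiv), Et3N (3 equiv), 110 °C; H2O, 60 °C; 1 M HCl; crystallise
Reagents that add atoms: acetic anhydride, CC(=O)OC(C)=O
Why: In this Perkin condensation in its arylacetic acid (Oglialoro) variant, the three phenols are acetylated first, the enolate of 16 adds to the electron-poor aldehyde 15, and acetylation–elimination gives mainly the E acid with the two aryl groups cis, which crystallisation should free from the Z isomer.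

Step 9
Reactants: 17 (E)-2-(3-acetoxy-5-bromo-4-methoxyphenyl)-3-(4,5-diacetoxy-2,3-dibromophenyl)acrylic acid
Product: 18 (R)-2-(3-acetoxy-5-bromo-4-methoxyphenyl)-3-(4,5-diacetoxy-2,3-dibromophenyl)propanoic acid
Conditions: [Ir(cod)(SpinPHOX)][B(3,5-(CF3)2C6H3)4] (1 mol %), H2 (30 bar), Et3N (0.5 equiv), MeOH, 25 °C
Reagents that add atoms: none
Why: In this carboxylate-directed asymmetric hydrogenation of an α-aryl-β-substituted acrylic acid with a chiral iridium phosphine–oxazoline catalyst, the bound carboxylate holds the alkene in the chiral pocket, syn delivery of H2 to the Si face of C2 sets the R centre, the aryl bromides are inert to the cationic iridium hydride, and the substoichiometric amine stays bound as carboxylate salt so the acetates are spared.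

Step 10
Reactants: 18 (R)-2-(3-acetoxy-5-bromo-4-methoxyphenyl)-3-(4,5-diacetoxy-2,3-dibromophenyl)propanoic acid
Product: 19 methyl (R)-2-(3-bromo-5-hydroxy-4-methoxyphenyl)-3-(2,3-dibromo-4,5-dihydroxyphenyl)propanoate
Conditions: HCl (1.25 M in MeOH), argon, 45 °C
Reagents that add atoms: methanol, CO
Why: Fischer esterification and acid-catalysed transesterification of the three aryl acetates run together, and in the absence of base the α-aryl stereocentre should not enolise, so the R configuration is kept.

## Compound list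

| No. | Name | SMILES | Role |
|---|---|---|---|
| 1 | methyl 4-methoxyacetoacetate (methyl 4-methoxy-3-oxobutanoate) | COCC(=O)CC(=O)OC | starting material |
| 2 | dimethyl (E)-glutaconate (dimethyl (E)-pent-2-enedioate) | COC(=O)/C=C/CC(=O)OC | starting material |
| 3 | dimethyl 3-(1,4-dimethoxy-1,3-dioxobutan-2-yl)pentanedioate (racemic, enolisable) | COCC(=O)C(C(=O)OC)C(CC(=O)OC)CC(=O)OC | intermediate |
| 4 | methyl 3-methoxy-6-(2-methoxy-2-oxoethyl)-2,4-dioxocyclohexane-1-carboxylate (drawn as keto tautomer, stereoisomer mixture) | COC(=O)CC1CC(=O)C(OC)C(=O)C1C(=O)OC | intermediate |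
| 5 | methyl 2-(4-methoxy-3,5-dioxocyclohexyl)acetate (drawn as diketone) | COC(=O)CC1CC(=O)C(OC)C(=O)C1 | intermediate |
| 6 | [5-(2-methoxy-2-oxoethyl)-2-methoxy-3-oxocyclohex-1-en-1-yl]oxytriphenylphosphonium bromide (racemic) | COC(=O)CC1CC(=O)C(OC)=C(O[P+](c2ccccc2)(c2ccccc2)c2ccccc2)C1.[Br-] | intermediate |
| 7 | methyl 2-(3-bromo-4-methoxy-5-oxocyclohex-3-en-1-yl)acetate (racemic) | COC(=O)CC1CC(=O)C(OC)=C(Br)C1 | intermediate |
| 8 | methyl 2-[5-bromo-4-methoxy-3-(trimethylsilyloxy)cyclohexa-2,4-dien-1-yl]acetate (racemic) | COC(=O)CC1C=C(O[Si](C)(C)C)C(OC)=C(Br)C1 | intermediate |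
| 9 | methyl 2-(2,5-dibromo-4-methoxy-3-oxocyclohex-4-en-1-yl)acetate (racemic, diastereomer mixture) | COC(=O)CC1CC(Br)=C(OC)C(=O)C1Br | intermediate |
| 10 | methyl 2-(3-bromo-5-hydroxy-4-methoxyphenyl)acetate | COC(=O)Cc1cc(O)c(OC)c(Br)c1 | intermediate |
| 11 | 2-(3-bromo-5-hydroxy-4-methoxyphenyl)acetic acid | OC(=O)Cc1cc(O)c(OC)c(Br)c1 | intermediate |
| 12 | 5-bromovanillin (3-bromo-4-hydroxy-5-methoxybenzaldehyde) | COc1cc(C=O)cc(Br)c1O | starting material |
| 13 | 2,3-dibromo-4-hydroxy-5-methoxybenzaldehyde | COc1cc(C=O)c(Br)c(Br)c1O | intermediate |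
| 14 | 2,3-dibromo-4,5-dihydroxybenzaldehyde | O=Cc1cc(O)c(O)c(Br)c1Br | intermediate |
| 15 | 4,5-diacetoxy-2,3-dibromobenzaldehyde | O=Cc1cc(OC(C)=O)c(OC(C)=O)c(Br)c1Br | intermediate |
| 16 | acetic 2-(3-acetoxy-5-bromo-4-methoxyphenyl)acetic anhydride | CC(=O)OC(=O)Cc1cc(OC(C)=O)c(OC)c(Br)c1 | intermediate |
| 17 | (E)-2-(3-acetoxy-5-bromo-4-methoxyphenyl)-3-(4,5-diacetoxy-2,3-dibromophenyl)acrylic acid | OC(=O)/C(=C/c1cc(OC(C)=O)c(OC(C)=O)c(Br)c1Br)c1cc(OC(C)=O)c(OC)c(Br)c1 | intermediate |
| 18 | (R)-2-(3-acetoxy-5-bromo-4-methoxyphenyl)-3-(4,5-diacetoxy-2,3-dibromophenyl)propanoic acid | OC(=O)[C@H](Cc1cc(OC(C)=O)c(OC(C)=O)c(Br)c1Br)c1cc(OC(C)=O)c(OC)c(Br)c1 | intermediate |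
| 19 | methyl (R)-2-(3-bromo-5-hydroxy-4-methoxyphenyl)-3-(2,3-dibromo-4,5-dihydroxyphenyl)propanoate | COC(=O)[C@H](Cc1cc(O)c(O)c(Br)c1Br)c1cc(O)c(OC)c(Br)c1 | target |

## Step count and risks

Total step count: 10. Longest linear sequence: 8 (steps 1–5, 8, 9, 10).

**Step 1.**
- Risk: self-condensation of the acceptor through its own vinylogous malonate anion, or retro-Claisen loss of the methoxyacetyl unit from the adduct, may outrun addition and ring closure.
- Fallback (from 2, back at 3 and then 4): the C1–C2 bond is made with a donor whose addition to glutaconates is classical, and the methoxyacetyl unit is brought in by acylation.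
- Dimethyl malonate is added to 2 (catalytic NaOMe, MeOH) to give trimethyl 2-(2-methoxy-2-oxoethyl)propane-1,1,3-tricarboxylate F1.
- Krapcho dealkoxycarbonylation (NaCl, wet DMSO, 150 °C) gives dimethyl 3-(2-methoxy-2-oxoethyl)pentanedioate F2.
- LiN(SiMe3)2 (2.2 equiv, THF, −78 °C) followed by methoxyacetyl chloride C-acylates one of the three equivalent arms to 3.
- NaOMe in refluxing MeOH closes 3 to 4 by the same Dieckmann bond.

**Step 4.**
- Risk: electrophilic bromine may attack the methoxy-substituted double bond or the newly formed phenol, and DBU may displace the vinylic bromide by addition–elimination.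
- Fallback (from 7, back at 10): dehydrogenation by selenoxide syn-elimination, with no electrophilic bromine and no amidine base.
- LiN(SiMe3)2 (THF, −78 °C) then PhSeBr gives methyl 2-[5-bromo-4-methoxy-3-oxo-2-(phenylselanyl)cyclohex-4-en-1-yl]acetate F3.
- H2O2/pyridine (CH2Cl2, 0 °C) oxidises it to the selenoxide F4.
- F4 eliminates toward the ring CH that bears the side chain and enolises to 10.

**Step 9.**
- Risk: slow turnover and poor facial selectivity may arise because the ortho bromine twists ring B and crowds the trisubstituted alkene; loss of acetate groups could then let the free catechol bind the metal.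
- Fallback (from 10 and 14, back at 19): Evans asymmetric alkylation, in which an oxazolidinone rather than a catalyst fixes C2.
- Ring A partner:
  - Phenol 10 is capped (MOMCl, iPr2NEt) to methyl 2-[3-bromo-4-methoxy-5-(methoxymethoxy)phenyl]acetate F5.
  - F5 is saponified (LiOH) to 2-[3-bromo-4-methoxy-5-(methoxymethoxy)phenyl]acetic acid F6.
  - F6 is activated (PivCl, Et3N) as the pivalic mixed anhydride F7.
  - F7 is coupled with (R)-4-benzyloxazolidin-2-one (n-BuLi, THF, −78 °C) to the N-arylacetyl imide F8.
- Ring B partner: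
  - Aldehyde 14 is converted (MOMCl, iPr2NEt) to 2,3-dibromo-4,5-bis(methoxymethoxy)benzaldehyde F9.
  - F9 is reduced (NaBH4, MeOH) to [2,3-dibromo-4,5-bis(methoxymethoxy)phenyl]methanol F10.
  - F10 is brominated under Appel conditions (CBr4, PPh3) to 2,3-dibromo-4,5-bis(methoxymethoxy)benzyl bromide F11.
- Union and release:
  - NaN(SiMe3)2 (THF, −78 °C) turns F8 into its chelated Z-enolate, which F11 attacks on the face away from the auxiliary benzyl group to give the (R)-configured alkylated imide F12.
  - LiOH/H2O2 (THF/H2O, 0 °C) releases the tris-MOM (R)-acid F13.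
  - Methanolic HCl as in step 10 esterifies F13 and removes the three MOM groups to give 19.

## Further compounds

F1 | step 1 | trimethyl 2-(2-methoxy-2-oxoethyl)propane-1,1,3-tricarboxylate | COC(=O)CC(CC(=O)OC)C(C(=O)OC)C(=O)OC
F2 | step 1 | dimethyl 3-(2-methoxy-2-oxoethyl)pentanedioate | COC(=O)CC(CC(=O)OC)CC(=O)OC
F3 | step 4 | methyl 2-[5-bromo-4-methoxy-3-oxo-2-(phenylselanyl)cyclohex-4-en-1-yl]acetate (racemic) | COC(=O)CC1CC(Br)=C(OC)C(=O)C1[Se]c1ccccc1
F4 | step 4 | methyl 2-[5-bromo-4-methoxy-3-oxo-2-(phenylseleninyl)cyclohex-4-en-1-yl]acetate (racemic) | COC(=O)CC1CC(Br)=C(OC)C(=O)C1[Se](=O)c1ccccc1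
F5 | step 9 | methyl 2-[3-bromo-4-methoxy-5-(methoxymethoxy)phenyl]acetate | COC(=O)Cc1cc(OCOC)c(OC)c(Br)c1
F6 | step 9 | 2-[3-bromo-4-methoxy-5-(methoxymethoxy)phenyl]acetic acid | OC(=O)Cc1cc(OCOC)c(OC)c(Br)c1
F7 | step 9 | 2-[3-bromo-4-methoxy-5-(methoxymethoxy)phenyl]acetic pivalic anhydride | CC(C)(C)C(=O)OC(=O)Cc1cc(OCOC)c(OC)c(Br)c1
F8 | step 9 | (R)-4-benzyl-3-{2-[3-bromo-4-methoxy-5-(methoxymethoxy)phenyl]acetyl}oxazolidin-2-one | O=C(Cc1cc(OCOC)c(OC)c(Br)c1)N1[C@H](Cc2ccccc2)COC1=O
F9 | step 9 | 2,3-dibromo-4,5-bis(methoxymethoxy)benzaldehyde | O=Cc1cc(OCOC)c(OCOC)c(Br)c1Br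
F10 | step 9 | [2,3-dibromo-4,5-bis(methoxymethoxy)phenyl]methanol | OCc1cc(OCOC)c(OCOC)c(Br)c1Br
F11 | step 9 | 2,3-dibromo-4,5-bis(methoxymethoxy)benzyl bromide | BrCc1cc(OCOC)c(OCOC)c(Br)c1Br
F12 | step 9 | (R)-4-benzyl-3-{(R)-2-[3-bromo-4-methoxy-5-(methoxymethoxy)phenyl]-3-[2,3-dibromo-4,5-bis(methoxymethoxy)phenyl]propanoyl}oxazolidin-2-one | O=C([C@H](Cc1cc(OCOC)c(OCOC)c(Br)c1Br)c1cc(OCOC)c(OC)c(Br)c1)N1[C@H](Cc2ccccc2)COC1=O
F13 | step 9 | (R)-2-[3-bromo-4-methoxy-5-(methoxymethoxy)phenyl]-3-[2,3-dibromo-4,5-bis(methoxymethoxy)phenyl]propanoic acid | OC(=O)[C@H](Cc1cc(OCOC)c(OCOC)c(Br)c1Br)c1cc(OCOC)c(OC)c(Br)c1
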